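## Structural features

The target 24 is a tetracyclic keto lactone acid in which ring A (cyclohexane) is cis-fused to ring B (δ-lactone) as an octahydroisochromen-1-one, numbered here C1 (lactone carbonyl), O2, C3 (OCH2), C4, C4a, C5–C8, C8a. C4 is a quaternary spiro carbon and at the same time C2′ of an 8′,8′-dimethyl-6′-oxabicyclo[3.2.1]octan-3′-one, in which ring C is the cyclohexanone (C1′–C5′, C8′) and ring D the tetrahydrofuran closed by the O6′–C7′H2 bridge between C5′ and C1′. Of the seven stereocentres four are contiguous, C1′(R)–C4(S)–C4a(R)–C8a(S); the ether carbon C5′(R) lies across the CMe2 bridge, and the remote pair is C7(R) and C2(R) of the propanoic acid, which sits equatorial on ring A, 1,3-trans to the lactone carbonyl and 1,4-trans to the spiro carbon. The ring C ketone is a β-alkoxy ketone, so enolisation toward C4′ can open ring D by E1cB elimination. The lactone CH2O hangs on the α-carbon of that ketone, so base-mediated opening of ring B would expose a β-hydroxy ketone that can lose formaldehyde by retro-aldol cleavage, and C8a–H and the acid α-H are epimerisable. The real difficulty is the spiro carbon, wedged between a CMe2-flanked bridgehead, a ketone and ring A, with its ring A substituent axial on ring C and syn to one methyl group; the C7/C2 pair, in addition, has no neighbouring functionality in the target. The key step exploits the fact that C4a and C8a are adjacent CH carbons with cis hydrogens and are the β- and α-carbons of the lactone carbonyl, which is the retron of a [4+2] addition across the C=C bond of a spiro 5,6-dihydropyran-2-one. A 2-silyloxy diene then leaves oxygen on C6, next to C7, which supplies the handle that the side chain lacks.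

## Logic of the disconnections

24 from 23: only the O–CH2Ph bond of the ester is cut. A benzyl ester is chosen because its removal needs no base; hydroxide would open ring B and set up retro-aldol and E1cB damage. The forward step must be a neutral hydrogenolysis with no other reducible group present.

23 from 21 via 22: a carbonyl is added retrosynthetically at C6. It makes C7 an enolisable, alkylatable position and lets C7 be set thermodynamically. The forward demand is deoxygenation of one ketone in the presence of the hindered ring C ketone, a lactone and an ester, without touching C7.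

21 from 16 and 18 (via 19 and 20): the C7–C2 bond is cut. The C2 configuration comes from the chiral pool by SN2 inversion, and C7 is left to equilibrate. This splits off a three-carbon unit and leaves a regio-defined enol ether. The forward step needs a regiospecific enolate at C7, C-alkylation and clean inversion.

16 from 13 and 15: the C4a–C5 and C8–C8a bonds are cut together. This removes ring A and two stereocentres in one operation and leaves a dienophile whose only stereochemical information lies in the rigid rings C and D. The forward step needs the diene to add to one face of the lactone alkene with the silyloxy carbon para to C8a. The stereodescriptors of 13, 16 and 24 agree centre by centre. 15 comes from 14 and 18 from 17 by one functional-group step each.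

13 from 11 via 12, and 11 from 10: the lactone acyl–oxygen bond and the ring B C=C bond are cut. A Z-selective olefination of a non-enolisable aldehyde followed by ring closure is the shortest way to a 5,6-dihydropyran-2-one. The oxygen arm must stay protected until the aldehyde is consumed, because a free hydroxymethyl group next to a β-keto aldehyde would undergo retro-aldol cleavage under base.

10 from 9, and 9 from 7 via 8, and 7 from 6: the C5′–O6′ bond of ring D is cut, as an intramolecular oxa-Michael addition, and the C7′ oxidation level is adjusted. Ring D is closed only after the spiro carbon is complete. In the monocyclic enone only one α-position can enolise, whereas the bicyclic ketone has two competing α-positions, one of them β to the ring oxygen. Closing ring D before the unsaturated ester exists also removes a second Michael acceptor. The forward demand is a chemoselective alkene cleavage and aldehyde reduction beside an enone.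

6 from 5, 5 from 4, and 4 from 3: the two C–C bonds from the future spiro carbon to its one-carbon arms are cut. The arm that becomes the lactone CH2O is introduced first. The formyl equivalent is introduced second, so that it enters anti to the neighbouring vinyl group and the oxygen arm ends cis to it. The forward demand is this facial selectivity.

3 from 2, and 2 from 1: the bond from C1′ to its one-carbon substituent is cut, with vinyl as a masked hydroxymethyl group. This reduces the problem to the desymmetrisation of an achiral dienone. The forward step must select one of two enantiotopic faces at a β-carbon next to a quaternary centre.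

## Other disconnections considered

Alternative 1: The C4a–C8a bond is cut and ring B is opened, so that ring A arises by ring contraction of the cis-5,6-disubstituted δ-valerolactone A1. Forward, the silyl ketene acetal of A1 would undergo an Ireland–Claisen rearrangement through a boat transition state to give the cyclohexene diacid A2.
- In favour: the cyclic transition state transfers the carbinol configuration to C4a and C8a. C7 and the side-chain centre are installed beforehand in a small lactone, so no late alkylation or deoxygenation of ring A is needed. On that point the alternative is the better plan.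
- Against: the alkene terminus that must bond is attached to the fully substituted spiro carbon. The quaternary centre with its E-alkenyl arm has to be built without the help of rings C and D. Enolisation must be done beside a Michael-accepting enone and a second carboxyl whose α-centre can epimerise. After the rearrangement there remain alkene hydrogenation beside an enone, two deprotections, lactonisation and the oxa-Michael closure.
- Comparison: on structure it is more convergent, which counts in its favour. On mechanism it offers intramolecular control of C4a/C8a relative to C7, where the chosen plan offers control relative to the spiro centre by a rigid bicycle; the two are about equal. On step economy the chosen plan is shorter.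

Alternative 2: The C8′–C5′ bond and the ring D oxygen are disconnected back to the pinane skeleton. Forward, irradiation of apoverbenone A3 would give the cyclobutanone A4 by a 1,3-alkyl shift. Baeyer–Villiger insertion and reduction of the lactone carbonyl would then give ring D.
- In favour: both bridgehead centres and the CMe2 group come from the chiral pool, so no enantioselective catalysis is needed. On absolute stereocontrol it is the equal or the better of the chosen plan.
- Against: by descriptor analysis A4 corresponds to (1S,5S)-A3, the antipode of the series derived from the abundant (−)-β-pinene. A4 is itself photolabile. The Baeyer–Villiger step must choose between two secondary α-carbons while an alkene is present. A4 carries an alkene where the target needs the ring C ketone, and the future spiro carbon is an unfunctionalised allylic CH2. Rings A and B are not addressed.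
- Comparison: it is complementary to the chosen key step, not a rival to it. It could reach ring D in about as many steps, but the ketone and the quaternary centre would then have to be installed without the single-enolisable-site advantage used in steps 3 to 5.

Alternative 3: The C4–C1′ bond is cut and ring C is contracted to a cyclopentanol carrying a 2,2-disubstituted epoxide, A5. Forward, a Lewis acid would open the epoxide at its tertiary carbon and the ring carbon bearing CH2OSi would shift to it, giving the β-hydroxy ketone A6.
- In favour: the shift is stereospecific, with inversion at the epoxide carbon and retention in the migrating carbon, so the spiro configuration is relayed, not selected. On the spiro centre this is the better plan. The CH2OH arm for ring B appears directly.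
- Against: two ring carbons can migrate, and the desired one is the more hindered. The epoxide must be made diastereoselectively on a 1,1-disubstituted alkene attached to C4a. Ring C arrives without the C5′ oxygen, so desaturation and oxa-Michael closure follow. C1 and the side-chain carboxyl are at the alcohol level and need two late oxidations. Ring A with four stereocentres must be made first.
- Comparison: mechanistically it is the more predictable at C4 and the less predictable in migratory selectivity. On step economy it is clearly longer.

Key step: step 12

Assumption: the gem-dimethyl group does not reverse the usual sense of induction of the (R)-BINAP complex formed from [Rh(cod)2]PF6 (otherwise the other ligand enantiomer is used), and benzyl (R)-lactate is taken as the commercial source of the propanoate unit.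

## Steps

Step 1
Reactants: 1 4,4-dimethylcyclohex-2-en-1-one
Product: 2 4,4-dimethylcyclohexa-2,5-dien-1-one
Conditions: DDQ (1.3 equiv), dioxane, reflux
Reagents that add atoms: none
Why: Quinone dehydrogenation of the enone through its dienol (hydride transfer from C5 to DDQ); the quaternary C4 blocks aromatisation, so the cross-conjugated dienone is the end point.

Step 2
Reactants: 2 4,4-dimethylcyclohexa-2,5-dien-1-one
Product: 3 (5R)-5-ethenyl-4,4-dimethylcyclohex-2-en-1-one
Conditions: CH2=CHBF3K (1.1 equiv), [Rh(cod)2]PF6 (3 mol %), (R)-BINAP (3.3 mol %), toluene–H2O 10:1, 100 °C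
Reagents that add atoms: potassium vinyltrifluoroborate, C=C[B-](F)(F)F.[K+]
Why: Hayashi–Miyaura reaction: a vinyl complex of monovalent rhodium inserts one of the two homotopic C=C bonds and water protonates the oxa-π-allyl species. (R)-BINAP, the antipode of the ligand that turns cyclohex-2-enone into (S)-3-substituted cyclohexanones, should select the face that gives the 5R centre (the future C1′). Limiting the boron reagent suppresses a second addition.

Step 3
Reactants: 3 (5R)-5-ethenyl-4,4-dimethylcyclohex-2-en-1-one
Product: 4 trans-6-(benzyloxymethyl)-5-ethenyl enone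
Conditions: LiN(iPr)2 (LDA), THF, −78 °C; BnOCH2Cl, −78 → −30 °C
Reagents that add atoms: benzyl chloromethyl ether, ClCOCc1ccccc1
Why: Only C6 carries enolisable hydrogens because C4 is quaternary; SN2 alkylation of the cross-conjugated lithium dienolate (no polar cosolvent, to favour C- over O-alkylation) should give mainly the 5,6-trans product. The C6 configuration is erased in step 4, so its ratio is immaterial.

Step 4
Reactants: 4 trans-6-(benzyloxymethyl)-5-ethenyl enone
Product: 5 trimethylsilyl dienol ether
Conditions: TMSOTf, Et3N, CH2Cl2, 0 °C
Reagents that add atoms: trimethylsilyl trifluoromethanesulfonate, C[Si](C)(C)OS(=O)(=O)C(F)(F)F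
Why: Soft enolisation and O-silylation; the single α′-hydrogen guarantees one regioisomer of the 2-silyloxy diene.

Step 5
Reactants: 5 trimethylsilyl dienol ether
Product: 6 quaternary β-keto dimethyl acetal (benzyloxymethyl cis to ethenyl)
Conditions: HC(OMe)3, TMSOTf (10 mol %), CH2Cl2, −78 °C; pyridine quench
Reagents that add atoms: trimethyl orthoformate, COC(OC)OC
Why: Mukaiyama-type alkylation: the dimethoxycarbenium ion generated from the orthoformate attacks C6 of the silyl enol ether. Approach anti to the neighbouring ethenyl group should place CH(OMe)2 trans and the benzyloxymethyl arm cis to it, which is the C4/C1′ relationship of the target.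

Step 6
Reactants: 6 quaternary β-keto dimethyl acetal
Product: 7 keto aldehyde (ethenyl cleaved to formyl)
Conditions: O3, CH2Cl2–MeOH, −78 °C (Sudan red end point); Me2S, −78 °C → rt
Reagents that add atoms: ozone, [O-][O+]=O
Why: Ozonolysis with reductive work-up; electrophilic ozone cleaves the isolated terminal alkene far faster than the electron-poor enone, and the indicator prevents over-oxidation of the benzyl ether.

Step 7
Reactants: 7 keto aldehyde
Product: 9 bicyclic ether ketone with rings C and D, via hydroxymethyl enone 8 (not isolated)
Conditions: NaBH4 (0.5 equiv), MeOH–CH2Cl2, −78 °C; then K2CO3 (cat.), MeOH, 0 °C → rt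
Reagents that add atoms: none
Why: Hydride reduces the aldehyde much faster than the conjugated ketone flanked by a quaternary carbon. The primary alcohol then adds 5-exo-trig to the enone β-carbon (intramolecular oxa-Michael addition), which is possible only on the face that carries the CH2OH group, so C5′ is dictated by C1′ and ring D closes.

Step 8
Reactants: 9 bicyclic ether ketone
Product: 10 bicyclic keto aldehyde
Conditions: TFA–H2O 9:1, CH2Cl2, 0 °C
Reagents that add atoms: water, O
Why: Acid hydrolysis of the dimethyl acetal; the aldehyde sits on a quaternary carbon and cannot enolise, and the benzyl ether keeps the neighbouring oxygen arm from retro-aldol cleavage.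

Step 9
Reactants: 10 bicyclic keto aldehyde
Product: 11 Z-enoate
Conditions: (CF3CH2O)2P(O)CH2CO2Me, KN(SiMe3)2 (KHMDS), 18-crown-6, THF, −78 °C
Reagents that add atoms: methyl bis(2,2,2-trifluoroethyl)phosphonoacetate, COC(=O)CP(=O)(OCC(F)(F)F)OCC(F)(F)F
Why: Still–Gennari variant of the Horner–Wadsworth–Emmons olefination: the electron-poor phosphonate and the dissociated potassium ion make elimination from the kinetic adduct fast, which gives the Z alkene. The stabilised anion neither adds to the hindered ketone nor deprotonates its α-CH2.

Step 10
Reactants: 11 Z-enoate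
Product: 13 spiro α,β-unsaturated δ-lactone, via hydroxy Z-ester 12 (not isolated)
Conditions: BCl3, C6HMe5, CH2Cl2, −78 °C; MeOH quench; PPTS (cat.), CH2Cl2, rt
Reagents that add atoms: none
Why: Lewis acid cleavage of the benzyl ether with pentamethylbenzene as cation scavenger at −78 °C should leave alkene, ketone and the dialkyl ether of ring D intact. The freed neopentyl alcohol is held beside the Z ester and closes the six-membered lactone by acid-catalysed transesterification.

Step 11
Reactants: 14 but-3-en-2-one
Product: 15 2-(tert-butyldimethylsilyloxy)buta-1,3-diene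
Conditions: TBSOTf, Et3N, Et2O, 0 °C
Reagents that add atoms: tert-butyldimethylsilyl trifluoromethanesulfonate, CC(C)(C)[Si](C)(C)OS(=O)(=O)C(F)(F)F
Why: Soft enolisation and O-silylation of the methyl ketone gives the 2-silyloxy diene.

Step 12
Reactants: 13 spiro α,β-unsaturated δ-lactone; 15 2-(tert-butyldimethylsilyloxy)buta-1,3-diene
Product: 16 cis-fused ring A silyl enol ether
Conditions: diene in fourfold excess, CH2Cl2, 13 kbar, 40 °C, 72 h (BHT)
Reagents that add atoms: none
Why: Concerted, asynchronous normal-demand [4+2] cycloaddition of the s-cis diene to the lactone C=C bond; the closest known reaction type is the pressure-promoted Diels–Alder reaction of 5,6-dihydro-2H-pyran-2-ones with 2-silyloxybuta-1,3-dienes. Ring A is closed by intermolecular annulation, both new bonds (C4a–C5 and C8–C8a) forming in one step on one face of the alkene. Regiochemistry follows from the diene HOMO: the CH2 terminus next to the silyloxy carbon has the largest coefficient and bonds to the lactone β-carbon, which puts the enol ether oxygen on C6 and its double bond toward C7. The cis relation of C4a and C8a is fixed by suprafacial addition to a ring alkene. Their sense relative to the spiro centre is set by facial selection: the β-carbon is axial on ring C and syn-axial to one methyl group of C8′, which screens the face turned to the bridgehead C1′, so the diene should add to the face flanked by the planar C3′ carbonyl. Only regio- and facial selectivity are needed; there is no endo/exo question because the diene termini are unsubstituted. Pressure is preferred to a Lewis acid because the transition state at the neopentyl β-carbon is compact, the β-alkoxy ketone and the enol ether stay untouched, and a stepwise Mukaiyama–Michael path is avoided.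

Step 13
Reactants: 17 benzyl (2R)-2-hydroxypropanoate
Product: 18 benzyl (2R)-2-(trifluoromethylsulfonyloxy)propanoate
Conditions: Tf2O, 2,6-lutidine, CH2Cl2, −78 → 0 °C
Reagents that add atoms: trifluoromethanesulfonic anhydride, O=S(=O)(OS(=O)(=O)C(F)(F)F)C(F)(F)F
Why: O-Sulfonylation does not touch the stereocentre; the triflate is kept cold and used at once.

Step 14
Reactants: 16 cis-fused ring A silyl enol ether; 18 benzyl (2R)-2-(trifluoromethylsulfonyloxy)propanoate
Product: 21 ring A keto benzyl ester (7R; side chain equatorial), via sulfonium enolate 19 (not isolated), via C7-epimeric keto ester 20 (not isolated)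
Conditions: TASF (1.05 equiv) added to 16 + 18, THF, −78 °C; work-up; DBU (cat.), toluene, rt
Reagents that add atoms: none
Why: Fluoride cleaves the Si–O bond and releases the enolate regiospecifically at C7; SN2 displacement of the secondary α-triflyloxy ester proceeds with inversion, turning the (R)-lactate centre into the (2R)-propanoate centre. DBU then equilibrates C7, which is α to the ketone, to the epimer with the side chain equatorial; the ring A chair is anchored by the bulky spiro carbon, so this is the target configuration. The lactone α-centre and the ester α-centre are far less acidic and should not move, and any retro-oxa-Michael opening of ring D is reversible under the kind of mild base that closed it in step 7.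

Step 15
Reactants: 21 ring A keto benzyl ester
Product: 22 C6 tosylhydrazone
Conditions: TsNHNH2 (1.05 equiv), EtOH, 40 °C
Reagents that add atoms: 4-methylbenzenesulfonohydrazide, Cc1ccc(cc1)S(=O)(=O)NN
Why: Condensation at the less hindered ketone; the ring C ketone is flanked by the quaternary spiro carbon and should react much more slowly.

Step 16
Reactants: 22 C6 tosylhydrazone
Product: 23 deoxygenated benzyl ester
Conditions: catecholborane, CHCl3, 0 °C → rt; NaOAc·3H2O, reflux
Reagents that add atoms: none
Why: Reductive deoxygenation of a tosylhydrazone: hydride adds to the C=N carbon, acetate then induces loss of sulfinate and nitrogen. The conditions are non-basic and should tolerate the ester, the lactone and the hindered ketone and leave C7 untouched.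

Step 17
Reactants: 23 deoxygenated benzyl ester
Product: 24 target acid
Conditions: H2 (1 atm), Pd/C, EtOAc, rt
Reagents that add atoms: none
Why: Hydrogenolysis of the benzyl ester under neutral conditions; no base is used, so the lactone, the β-alkoxy ketone and the two epimerisable α-centres are not at risk.

## Compound list

1 | 4,4-dimethylcyclohex-2-en-1-one | CC1(C)CCC(=O)C=C1 | starting material
2 | 4,4-dimethylcyclohexa-2,5-dien-1-one | CC1(C)C=CC(=O)C=C1 | intermediate
3 | (5R)-5-ethenyl-4,4-dimethylcyclohex-2-en-1-one | C=C[C@H]1CC(=O)C=CC1(C)C | intermediate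
4 | (5S,6R)-6-[(benzyloxy)methyl]-5-ethenyl-4,4-dimethylcyclohex-2-en-1-one (5,6-trans) | C=C[C@H]1[C@H](COCc2ccccc2)C(=O)C=CC1(C)C | intermediate
5 | {[(3R)-2-[(benzyloxy)methyl]-3-ethenyl-4,4-dimethylcyclohexa-1,5-dien-1-yl]oxy}trimethylsilane | C=C[C@H]1C(COCc2ccccc2)=C(O[Si](C)(C)C)C=CC1(C)C | intermediate
6 | (5R,6S)-6-[(benzyloxy)methyl]-6-(dimethoxymethyl)-5-ethenyl-4,4-dimethylcyclohex-2-en-1-one (benzyloxymethyl cis to ethenyl) | C=C[C@H]1[C@](COCc2ccccc2)(C(OC)OC)C(=O)C=CC1(C)C | intermediate
7 | (1R,2S)-2-[(benzyloxy)methyl]-2-(dimethoxymethyl)-6,6-dimethyl-3-oxocyclohex-4-ene-1-carbaldehyde | O=C[C@H]1[C@](COCc2ccccc2)(C(OC)OC)C(=O)C=CC1(C)C | intermediate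
8 | (5R,6S)-6-[(benzyloxy)methyl]-6-(dimethoxymethyl)-5-(hydroxymethyl)-4,4-dimethylcyclohex-2-en-1-one | OC[C@H]1[C@](COCc2ccccc2)(C(OC)OC)C(=O)C=CC1(C)C | intermediate
9 | (1R,2S,5R)-2-[(benzyloxy)methyl]-2-(dimethoxymethyl)-8,8-dimethyl-6-oxabicyclo[3.2.1]octan-3-one | COC(OC)[C@]1(COCc2ccccc2)C(=O)C[C@H]2OC[C@@H]1C2(C)C | intermediate
10 | (1R,2S,5R)-2-[(benzyloxy)methyl]-8,8-dimethyl-3-oxo-6-oxabicyclo[3.2.1]octane-2-carbaldehyde | O=C[C@]1(COCc2ccccc2)C(=O)C[C@H]2OC[C@@H]1C2(C)C | intermediate
11 | methyl (2Z)-3-[(1R,2S,5R)-2-[(benzyloxy)methyl]-8,8-dimethyl-3-oxo-6-oxabicyclo[3.2.1]octan-2-yl]prop-2-enoate | COC(=O)/C=C\[C@]1(COCc2ccccc2)C(=O)C[C@H]2OC[C@@H]1C2(C)C | intermediate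
12 | methyl (2Z)-3-[(1R,2S,5R)-2-(hydroxymethyl)-8,8-dimethyl-3-oxo-6-oxabicyclo[3.2.1]octan-2-yl]prop-2-enoate | COC(=O)/C=C\[C@]1(CO)C(=O)C[C@H]2OC[C@@H]1C2(C)C | intermediate
13 | (1R,2S,5R)-8,8-dimethyl-2′H-spiro[6-oxabicyclo[3.2.1]octane-2,3′-pyran]-3,6′-dione | O=C1C=C[C@]2(CO1)C(=O)C[C@H]3OC[C@@H]2C3(C)C | intermediate
14 | but-3-en-2-one | CC(=O)C=C | starting material
15 | 2-(tert-butyldimethylsilyloxy)buta-1,3-diene | C=CC(=C)O[Si](C)(C)C(C)(C)C | intermediate
16 | (1′R,4S,4aR,5′R,8aS)-6-[(tert-butyldimethylsilyl)oxy]-8′,8′-dimethyl-4a,5,8,8a-tetrahydro-1H,3H-spiro[isochromene-4,2′-[6]oxabicyclo[3.2.1]octane]-1,3′-dione | CC(C)(C)[Si](C)(C)OC1=CC[C@H]2[C@@H](C1)[C@]3(COC2=O)C(=O)C[C@H]4OC[C@@H]3C4(C)C | intermediate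
17 | benzyl (2R)-2-hydroxypropanoate | C[C@@H](O)C(=O)OCc1ccccc1 | starting material
18 | benzyl (2R)-2-{[(trifluoromethyl)sulfonyl]oxy}propanoate | C[C@@H](OS(=O)(=O)C(F)(F)F)C(=O)OCc1ccccc1 | intermediate
19 | tris(dimethylamino)sulfonium enolate of the ring A ketone (C6–O−, C6=C7; 1′R,4S,4aR,5′R,8aS) | [O-]C1=CC[C@H]2[C@@H](C1)[C@]3(COC2=O)C(=O)C[C@H]4OC[C@@H]3C4(C)C.CN(C)[S+](N(C)C)N(C)C | intermediate
20 | benzyl (2R)-2-[(1′R,4S,4aR,5′R,7S,8aS)-8′,8′-dimethyl-1,3′,6-trioxooctahydro-1H-spiro[isochromene-4,2′-[6]oxabicyclo[3.2.1]octan]-7-yl]propanoate (side chain axial) | C[C@@H](C(=O)OCc1ccccc1)[C@H]1C(=O)C[C@@H]2[C@H](C1)C(=O)OC[C@]23C(=O)C[C@H]4OC[C@@H]3C4(C)C | intermediate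
21 | benzyl (2R)-2-[(1′R,4S,4aR,5′R,7R,8aS)-8′,8′-dimethyl-1,3′,6-trioxooctahydro-1H-spiro[isochromene-4,2′-[6]oxabicyclo[3.2.1]octan]-7-yl]propanoate (side chain equatorial) | C[C@@H](C(=O)OCc1ccccc1)[C@@H]1C(=O)C[C@@H]2[C@H](C1)C(=O)OC[C@]23C(=O)C[C@H]4OC[C@@H]3C4(C)C | intermediate
22 | benzyl (2R)-2-[(1′R,4S,4aR,5′R,7R,8aS)-8′,8′-dimethyl-6-[2-(4-methylbenzenesulfonyl)hydrazinylidene]-1,3′-dioxooctahydro-1H-spiro[isochromene-4,2′-[6]oxabicyclo[3.2.1]octan]-7-yl]propanoate (NHTs anti to C7) | C[C@@H](C(=O)OCc1ccccc1)[C@@H]1/C(=N/NS(=O)(=O)c2ccc(C)cc2)C[C@@H]3[C@H](C1)C(=O)OC[C@]34C(=O)C[C@H]5OC[C@@H]4C5(C)C | intermediate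
23 | benzyl (2R)-2-[(1′R,4S,4aR,5′R,7R,8aS)-8′,8′-dimethyl-1,3′-dioxooctahydro-1H-spiro[isochromene-4,2′-[6]oxabicyclo[3.2.1]octan]-7-yl]propanoate | C[C@@H](C(=O)OCc1ccccc1)[C@@H]1CC[C@@H]2[C@H](C1)C(=O)OC[C@]23C(=O)C[C@H]4OC[C@@H]3C4(C)C | intermediate
24 | (2R)-2-[(1′R,4S,4aR,5′R,7R,8aS)-8′,8′-dimethyl-1,3′-dioxooctahydro-1H-spiro[isochromene-4,2′-[6]oxabicyclo[3.2.1]octan]-7-yl]propanoic acid | C[C@@H](C(=O)O)[C@@H]1CC[C@@H]2[C@H](C1)C(=O)OC[C@]21C(=O)C[C@H]2OC[C@@H]1C2(C)C | target

## Step count and least certain steps

Total: 17 steps. Longest linear sequence: 15 steps (steps 1–10, 12, 14–17); steps 11 and 13 are one-step side branches.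

Step 12 (key step). The most likely failure is slow cycloaddition at the neopentyl β-carbon, so that the diene is consumed by dimerisation or hydrolysis before it adds. Incomplete facial discrimination is the second concern. Fallback, from 13: cycloaddition with the more nucleophilic 1-methoxy-3-(trimethylsilyloxy)buta-1,3-diene (toluene, 110 °C) should give, with the same regiochemistry, the methoxy silyl enol ether cycloadduct F1. Dilute acid would remove the silyl group and methanol to give the cis-fused ring A enone F2. Rhodium-catalysed 1,4-hydrosilylation of F2 with tBuMe2SiH (RhCl(PPh3)3) would place the silyl enol ether between C6 and C7 and so return to 16.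

Step 2. The β-carbon is next to a quaternary centre, so insertion may be slow; a second addition to the product enone and imperfect differentiation of the two enantiotopic faces would lower both conversion and optical purity. Fallback, from 1: the same enantioselective vinyl addition on the mono-enone should give (3R)-3-ethenyl-4,4-dimethylcyclohexan-1-one F3. Kinetic enolisation on the unhindered side (LiN(iPr)2, TMSCl) would give the trimethylsilyl enol ether F4, and Saegusa–Ito oxidation (Pd(OAc)2, MeCN) would return to 3.

Step 5. The carbenium ion may not discriminate well between the face bearing the ethenyl group and the face bearing a pseudo-axial methyl group of C4, which would give epimers at the spiro carbon; the tetrasubstituted enol ether may also simply be desilylated. Fallback, from 3: the order is changed so that the hydroxymethyl arm is added on the bicyclic ketone, where one methyl of the bridge blocks one face. Silylation of 3 would give the trimethylsilyl dienol ether F5, and orthoformate alkylation the acetal enone F6. Ozonolysis would give the aldehyde F7; reduction would give the hydroxymethyl enone F8, which closes to the bicyclic acetal ketone F9. Aqueous acid would give the 2-(hydroxymethylene) ketone F10, whose acidity confines reaction to C2. Aldol addition of aqueous formaldehyde (NaHCO3) from the face anti to the syn-axial methyl would give the hydroxymethyl keto aldehyde F11. Benzylation under acid (benzyl 2,2,2-trichloroacetimidate, TfOH cat.) would return to 10.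

Step 14. The naked enolate may alkylate on oxygen with the hard triflate, or transfer a proton from the ring C ketone, which would scramble the enolate position and open ring D; fluoride may also attack the triflate. Fallback, from 16: aqueous HCl in THF would give the ring A diketone F12. Pyrrolidine (cat. TsOH, benzene, water removal) should condense at the unhindered ketone on the side away from C4a to give the pyrrolidine enamine F13. Stork enamine alkylation with 18 would give the iminium triflate F14, and buffered hydrolysis followed by the DBU equilibration would return to 21.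

Step 15. Condensation may also occur at the ring C ketone, and ene-hydrazine tautomerism may epimerise C7, which can no longer be corrected once the ketone is gone. Fallback, from 21: ethane-1,2-dithiol with BF3·OEt2 at 0 °C would give the C6 1,3-dithiolane F15, and desulfurisation with Raney Ni in EtOH would return to 23.

## Further compounds

F1 | step 12 | cycloadduct of 13 with 1-methoxy-3-(trimethylsilyloxy)buta-1,3-diene (8-methoxy-6-trimethylsilyloxy; C8 configuration immaterial) | COC1C=C(O[Si](C)(C)C)C[C@@H]2[C@H]1C(=O)OC[C@]23C(=O)C[C@H]4OC[C@@H]3C4(C)C
F2 | step 12 | cis-fused ring A enone (C6 ketone, C7=C8; 1′R,4S,4aR,5′R,8aS) | O=C1C=C[C@H]2[C@@H](C1)[C@]3(COC2=O)C(=O)C[C@H]4OC[C@@H]3C4(C)C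
F3 | step 2 | (3R)-3-ethenyl-4,4-dimethylcyclohexan-1-one | C=C[C@H]1CC(=O)CCC1(C)C
F4 | step 2 | {[(5R)-5-ethenyl-4,4-dimethylcyclohex-1-en-1-yl]oxy}trimethylsilane | C=C[C@H]1CC(O[Si](C)(C)C)=CCC1(C)C
F5 | step 5 | {[(3S)-3-ethenyl-4,4-dimethylcyclohexa-1,5-dien-1-yl]oxy}trimethylsilane | C=C[C@H]1C=C(O[Si](C)(C)C)C=CC1(C)C
F6 | step 5 | trans-6-(dimethoxymethyl)-5-ethenyl-4,4-dimethylcyclohex-2-en-1-one (5S) | C=C[C@H]1[C@H](C(OC)OC)C(=O)C=CC1(C)C
F7 | step 5 | trans-2-(dimethoxymethyl)-6,6-dimethyl-3-oxocyclohex-4-ene-1-carbaldehyde (1S) | O=C[C@H]1[C@H](C(OC)OC)C(=O)C=CC1(C)C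
F8 | step 5 | trans-6-(dimethoxymethyl)-5-(hydroxymethyl)-4,4-dimethylcyclohex-2-en-1-one (5S) | OC[C@H]1[C@H](C(OC)OC)C(=O)C=CC1(C)C
F9 | step 5 | (1S,5R)-2-(dimethoxymethyl)-8,8-dimethyl-6-oxabicyclo[3.2.1]octan-3-one (C2 epimerisable) | COC(OC)[C@@H]1C(=O)C[C@H]2OC[C@@H]1C2(C)C
F10 | step 5 | (1R,5R)-2-(hydroxymethylidene)-8,8-dimethyl-6-oxabicyclo[3.2.1]octan-3-one (hydrogen-bonded enol) | OC=C1C(=O)C[C@H]2OC[C@@H]1C2(C)C
F11 | step 5 | (1R,2S,5R)-2-(hydroxymethyl)-8,8-dimethyl-3-oxo-6-oxabicyclo[3.2.1]octane-2-carbaldehyde | O=C[C@]1(CO)C(=O)C[C@H]2OC[C@@H]1C2(C)C
F12 | step 14 | ring A diketone (C6 ketone; 1′R,4S,4aR,5′R,8aS) | O=C1CC[C@H]2[C@@H](C1)[C@]3(COC2=O)C(=O)C[C@H]4OC[C@@H]3C4(C)C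
F13 | step 14 | pyrrolidine enamine of the C6 ketone (C6=C7) | C1CCN(C1)C1=CC[C@H]2[C@@H](C1)[C@]3(COC2=O)C(=O)C[C@H]4OC[C@@H]3C4(C)C
F14 | step 14 | C7-alkylated pyrrolidinium triflate (C7 as formed) | C[C@@H](C(=O)OCc1ccccc1)C1C(=[N+]2CCCC2)C[C@@H]3[C@H](C1)C(=O)OC[C@]34C(=O)C[C@H]5OC[C@@H]4C5(C)C.[O-]S(=O)(=O)C(F)(F)F
F15 | step 15 | C6 1,3-dithiolane of 21 | C[C@@H](C(=O)OCc1ccccc1)[C@@H]1C2(SCCS2)C[C@@H]3[C@H](C1)C(=O)OC[C@]34C(=O)C[C@H]5OC[C@@H]4C5(C)C
A1 | alternative 1 | cis-5,6-disubstituted δ-valerolactone: (2R)-propanoic acid chain on C5, (E)-alkenyl on C6 ending at the quaternary carbon of the ring C enone (PMB ether and TBS ether arms) | C[C@@H](C(=O)O)[C@H]1CCC(=O)O[C@H]1/C=C/[C@]2(COCc3ccc(OC)cc3)C(=O)C=CC(C)(C)[C@H]2CO[Si](C)(C)C(C)(C)C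
A2 | alternative 1 | ring A cyclohexene diacid from the lactone-enolate Claisen rearrangement | C[C@@H](C(=O)O)[C@@H]1C=C[C@H]([C@H](C1)C(=O)O)[C@]2(COCc3ccc(OC)cc3)C(=O)C=CC(C)(C)[C@H]2CO[Si](C)(C)C(C)(C)C
A3 | alternative 2 | (1S,5S)-apoverbenone (6,6-dimethylbicyclo[3.1.1]hept-3-en-2-one) | O=C1C=C[C@@H]2C[C@H]1C2(C)C
A4 | alternative 2 | (1R,5S)-7,7-dimethylbicyclo[3.1.1]hept-2-en-6-one | C1C=C[C@H]2C(=O)[C@@H]1C2(C)C
A5 | alternative 3 | 1-(oxiran-2-yl)cyclopentanol carrying ring A on the epoxide carbon (carbinol configuration immaterial) | C[C@@H](CO[Si](C)(C)C(C)(C)C)[C@@H]1CC[C@H]([C@H](C1)COCc2ccc(OC)cc2)[C@@]3(CO3)C4(O)CCC(C)(C)[C@H]4CO[Si](C)(C)C(C)(C)C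
A6 | alternative 3 | α-quaternary β-hydroxy ketone with ring C formed | C[C@@H](CO[Si](C)(C)C(C)(C)C)[C@@H]1CC[C@H]([C@H](C1)COCc2ccc(OC)cc2)[C@]2(CO)C(=O)CCC(C)(C)[C@H]2CO[Si](C)(C)C(C)(C)C
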